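## Analysis of the target

Target 32 is a 1,2-dioxane. C3 is a peroxyhemiketal carbon carrying OH and the CH2CO2H arm (C1–C2), C4 is a methyl-bearing methine, C5 a methylene, and C6 a fully substituted carbon bound to O1, a methyl group and the C7–C16 chain. That chain has a second methyl-bearing methine at C8 and ends in a phenyl ring.

There are four stereocentres, (3S,4R,6S,8R). In the chair the C3 hydroxyl is axial (anomeric), the C4 methyl and the C6 side chain are equatorial and cis to each other, and the C6 methyl is axial. C8 lies outside the ring, 1,3 to C6 across C7.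

C3 is not a fixed centre: ring–chain tautomerism with the δ-hydroperoxy β-keto acid lets it settle in the axial-hydroxyl arrangement once C4 and C6 are correct. C4 cannot be left to equilibration in the same way. Its epimer has an equally good chair (both methyls equatorial, side chain axial), so the bias would be only the small difference between an axial CH3 and an axial CH2R; C4 therefore has to be set kinetically.

The sensitive elements are the O–O bond (no hydrogenation, phosphine, low-valent metal or strong hydride once it is present), the masked β-keto acid (decarboxylation or retro-Claisen cleavage in the open form, especially in base) and the hemiketal. Both carbons on the protected peroxide are fully substituted, so Kornblum–DeLaMare fragmentation is excluded.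

The hard part is the quaternary, oxygen-bearing C6 with a defined relation to the remote C8, a 1,3-relationship for which open-chain induction is unreliable. The plan rests on drawing C5–C6–C7–C8–C9–C10 as one cyclohexane, in which C6 and C8 are 1,3-ring positions and C5/C10 are a vicinal pair. On that ring the C6–O1 bond can be made stereospecifically, and a later cut of C5–C10 releases both chain ends.

## Retrosynthetic reasoning

**32 ⇒ 29 (C3–O2 and the ester).** The hemiketal bond is opened to the ketone and a protected hydroperoxide, and the acid is masked as a tert-butyl ester. This is cut last because the free peroxyhemiketal tolerates little. The forward step must unmask the hydroperoxide so that it closes onto the C3 ketone, and must free the acid without base.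

**29 ⇒ 27 (C2–C3).** The β-keto ester is cut between C2 and C3, leaving carboxylic acid 27 and a malonate half-ester as the C1–C2 donor. This avoids any enolate chemistry on a ketone that already carries the C4 stereocentre. The forward reaction is a decarboxylative C-acylation under near-neutral conditions.

**27 ⇒ 26 ⇒ 24 (C4–CH3).** The C4 methyl is removed from an acyl oxazolidinone. Since thermodynamic control at C4 is weak, the methyl is introduced by an auxiliary-controlled enolate alkylation that does not depend on C6 or C8. The forward reaction has to methylate the enolate 25 faster than it can attack the neighbouring peroxide.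

**24 ⇒ 23 ⇒ 18 + 22 (C4=C5).** The C4–C5 bond is made by olefination of the neopentyl, α-peroxy aldehyde 18 with the phosphonoacetyl imide 22. Choosing a reagent without the C4 methyl gives a 1,2-disubstituted, acyl-activated alkene, which a metal-free hydrogen transfer can reduce; a trisubstituted alkene next to the quaternary carbon would resist it.

**18 ⇒ 14 + 17 (C10=C11).** The phenylhexyl tail is cut at C10–C11, giving dialdehyde 14 and ylide 17 (from 16, from 15). The forward reaction relies on the large steric difference between the CH2–CHO end (C10) and the quaternary-flanked CHO (C5). The alkene geometry is irrelevant because it is saturated with the C4=C5 bond.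

**14 ⇒ 13 (reconnect C5–C10).** Joining the two aldehyde carbons gives cis-diol 13 on a cyclohexane. The ring reduces the 1,3-relationship of C6 and C8 to ring stereochemistry.

**13 ⇒ 12 ⇒ 11 ⇒ 10 (protecting groups and C6–O1, the key disconnection).** The peroxide is protected as a peroxyketal before the diol is cleaved, because a free α-hydroperoxy aldehyde is fragile. To make that protection unambiguous, the C10 oxygen is an acetate during the key step, so that 11 carries only one hindered hydroxyl beside the hydroperoxide. The C6–O1 bond is then cut to the all-cis epoxy acetate 10: a peroxide nucleophile opens the epoxide at its tertiary carbon with inversion.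

**10 ⇒ 9 ⇒ 8 ⇒ 7 (epoxide and carbinol).** The epoxide must lie on the face of the C8 methyl. That follows if the C10 hydroxyl is cis to the methyl (axial hydride delivery to enone 7) and then directs the epoxidation to its own face.

**7 ⇒ 6 ⇒ 5 ⇒ 3 ⇒ 2 ⇒ 1 (carbonyl transposition and the pool).** Enone 7 is the 1,3-transposed methyl adduct of enone 5. The transposition is needed because it places the carbonyl on the side of the methine that gives the correct enantiomer from (R)-pulegone 1. Enone 5 comes from 1 by a degradation in which sulfur is installed on the former isopropylidene carbon; a dehydrogenation of the derived 3-methylcyclohexanone would not be regioselective.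

## Alternatives that were turned down

**Alternative 1:** (4+3) cycloaddition to a meso cycloheptenone, then desymmetrisation.
- Disconnection: C4–C5 and C7–C8, with C3 and C9 joined as a ring alkene, so that C3–C9 form a seven-membered carbocycle whose carbonyl carbon is C6.
- Forward key step: the oxyallyl cation made from 1,1,3,3-tetrabromopropan-2-one A2 with a zerovalent iron carbonyl adds across the termini of (2E,4E)-hexa-2,4-diene A3. Reductive removal of the remaining bromines leaves meso cis-3,6-dimethylcyclohept-4-en-1-one A1.
- For: two operations from bulk chemicals, and the ring holds both methyl-bearing carbons C4 and C8 in a fixed cis relationship. C4 needs no auxiliary. On this point, and on steps to a stereodefined carbocycle, it is stronger than the chosen route.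
- Against: A1 is achiral, so the absolute configuration and the distinction between the C3 and C9 ends both depend on one enantioselective desymmetrisation that would have to be developed for this ring. The C6 carbonyl must then become a methyl- and peroxide-bearing quaternary carbon, which means an ionising perhydrolysis of a tertiary carbinol or a radical oxygenation on a flexible seven-membered ring; neither is stereospecific. Open-chain dienes are also the weakest partners for oxyallyl cations, and stepwise bond formation can erode the cis relationship.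
- Comparison: the chosen route spends an auxiliary sequence on C4, but takes C8 from the pool and makes C6 by an inversion dictated by a preformed epoxide. The two centres that cannot be corrected later are the secure ones.

**Alternative 2:** olefination union of a peroxy aldehyde and a keto phosphonate.
- Disconnection: the C4=C5 bond, dividing the molecule into C1–C4 and C5–C16.
- Forward key step: the dianion of methyl 4-(diethoxyphosphoryl)-3-oxopentanoate A6 condenses with (2S,4R)-2-[(2-methoxypropan-2-yl)peroxy]-2,4-dimethyl-12-phenyldodecanal A5 to give methyl (E)-6-[(2-methoxypropan-2-yl)peroxy]-4,6,8-trimethyl-3-oxo-16-phenylhexadec-4-enoate A4.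
- For: highly convergent; all of C1–C4 arrive in one step, and olefination of α-peroxy aldehydes spares the O–O bond. From the aldehyde to the keto ester it is clearly shorter than the chosen route (two steps against five).
- Against: it is an endgame and does not solve the stereochemical problem. A5 already contains C6 and C8, and an open-chain synthesis of that quaternary peroxide with 1,3-control is what is missing. The alkene of A4 is trisubstituted, conjugated and flanked by a quaternary carbon, a poor substrate for diimide, the only reductant the peroxide allows. C4 is created without control and left to an equilibration with little bias.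
- Comparison: the chosen route reaches 18, the Z-alkenyl counterpart of A5, through the ring template. It then uses the same kind of olefination with a phosphonoacetyl imide, so that the alkene is disubstituted and C4 is set by the auxiliary. The convergent olefination is kept as the fallback for step 18.

**Alternative 3:** vinylogous Mukaiyama addition to a cyclic peroxycarbenium ion.
- Disconnection: C6–C7, with the dioxane ring already closed.
- Forward key step: a silyl triflate Lewis acid ionises the C6 methoxy group of methyl 2-(3,6-dimethoxy-4,6-dimethyl-1,2-dioxan-3-yl)acetate A8. The peroxycarbenium ion is captured by the terminal CH2 of trimethyl[(3-methylbuta-1,3-dien-1-yl)oxy]silane A9, giving methyl 2-[3-methoxy-4,6-dimethyl-6-((E)-2-methyl-4-oxobut-2-enyl)-1,2-dioxan-3-yl]acetate A7.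
- For: the peroxide ring is made early by simple ketal chemistry and never has to be closed late. The quaternary C6 is formed by C–C bond formation on a ring that can direct the nucleophile, and the hydroperoxide needs no protecting group. On ring construction, and probably on step count, it is stronger than the chosen route.
- Against: A7 has C6 correct only relative to a C4 that is the wrong epimer, and C4 cannot be inverted while C3 is a ketal. C8 is still missing and would have to be created by an enantioselective conjugate reduction of a trisubstituted enal without hydrogenation catalysts and without relay from the ring. γ- versus α-attack of the dienol ether and fragmentation of a tertiary peroxycarbenium ion are further risks. The absolute configuration depends on an enantioenriched A8.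
- Comparison: the chosen strategy forms C6 stereospecifically rather than stereoselectively and takes C8 from the pool, at the price of a longer sequence and a late ring closure.

Key step: step 9

Assumption (chemistry): the C3 configuration of 32 is taken to be the thermodynamic one of the peroxyhemiketal (hydroxyl axial), so it is set by ring–chain equilibration once C4 and C6 are fixed; commercial (R)-(+)-pulegone is taken as the enantiopure source of C8.

## Route

Step 1
Reactants: 1 (R)-(+)-pulegone
Product: 2 pulegone oxide, (6R)-2,2,6-trimethyl-1-oxaspiro[2.5]octan-4-one (both epimers at the spiro carbon)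
Conditions: 30% aq. H2O2, NaOH (cat.), MeOH, 0 °C → rt
Reagents that add atoms: hydrogen peroxide, OO
Why: Weitz–Scheffer nucleophilic epoxidation of the enone; the new centre is lost in step 2, and the ring methine (C8 of the target) is not touched.

Step 2
Reactants: 2 pulegone oxide
Product: 3 (5R)-5-methyl-2-(phenylsulfanyl)cyclohexan-1-one (both C2 epimers)
Conditions: NaSPh, THF, reflux; aq. NH4Cl
Reagents that add atoms: sodium benzenethiolate, [Na+].[S-]c1ccccc1
Why: Thiolate opens the epoxy ketone at the α-carbon and the β-alkoxide undergoes retro-aldol loss of acetone; sulfur is thereby placed regiospecifically on the former isopropylidene carbon, which fixes where the alkene will form.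

Step 3
Reactants: 3 (5R)-5-methyl-2-(phenylsulfanyl)cyclohexan-1-one
Product: 5 (R)-5-methylcyclohex-2-en-1-one, via phenylsulfinyl ketone 4 (not isolated)
Conditions: 3-ClC6H4CO3H (1.0 equiv), CH2Cl2, −78 °C; then CaCO3, toluene, 80 °C
Reagents that add atoms: none
Why: Sulfide oxidation followed by thermal syn-elimination of the α-sulfinyl ketone; only C3 carries β-hydrogens, so the alkene can form only between C2 and C3.

Step 4
Reactants: 5 (R)-5-methylcyclohex-2-en-1-one
Product: 6 (5R)-1,5-dimethylcyclohex-2-en-1-ol (both C1 epimers)
Conditions: MeLi, Et2O, −78 °C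
Reagents that add atoms: methyllithium, [Li]C
Why: 1,2-addition of the hard organolithium to the enone; C1 becomes sp2 again in step 5, so its configuration does not matter.

Step 5
Reactants: 6 (5R)-1,5-dimethylcyclohex-2-en-1-ol
Product: 7 (S)-3,5-dimethylcyclohex-2-en-1-one
Conditions: [C5H5NH][CrO3Cl] (pyridinium chlorochromate), CH2Cl2, rt
Reagents that add atoms: pyridinium chlorochromate, [O-][Cr](=O)(=O)Cl.c1cc[nH+]cc1
Why: Dauben–Babler oxidative transposition ([3,3]-shift of the tertiary allylic chromate ester, then oxidation); moving the carbonyl to the other side of the methine is what makes the (R)-pool centre deliver the required enantiomer of the 3,5-dimethyl enone.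

Step 6
Reactants: 7 (S)-3,5-dimethylcyclohex-2-en-1-one
Product: 8 (1S,5S)-3,5-dimethylcyclohex-2-en-1-ol (hydroxyl cis to the C5 methyl)
Conditions: NaBH4, CeCl3·7H2O, MeOH, −78 °C
Reagents that add atoms: none
Why: Luche 1,2-reduction; hydride adds axially to the half-chair that keeps the C5 methyl equatorial, giving the equatorial alcohol cis to that methyl, which is the relationship that later places the epoxide on the methyl face.

Step 7
Reactants: 8 (1S,5S)-3,5-dimethylcyclohex-2-en-1-ol
Product: 9 (1S,2S,4R,6R)-4,6-dimethyl-7-oxabicyclo[4.1.0]heptan-2-ol (all-cis 2,3-epoxy-3,5-dimethylcyclohexan-1-ol: epoxide, hydroxyl and C5 methyl on one face)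
Conditions: VO(acac)2 (cat.), t-BuOOH, CH2Cl2, 0 °C → rt
Reagents that add atoms: tert-butyl hydroperoxide, CC(C)(C)OO
Why: Hydroxyl-directed epoxidation; the vanadium alkoxide delivers the peroxide oxygen to the alkene face syn to the hydroxyl, so the epoxide ends cis to the hydroxyl and to the ring methyl, fixing the configuration that step 9 inverts at the tertiary carbon.

Step 8
Reactants: 9 all-cis epoxy alcohol
Product: 10 (1S,2S,4R,6R)-4,6-dimethyl-7-oxabicyclo[4.1.0]heptan-2-yl acetate
Conditions: Ac2O, pyridine, DMAP (cat.), CH2Cl2, 0 °C → rt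
Reagents that add atoms: acetic anhydride, CC(=O)OC(C)=O
Why: Standard acylation of the secondary alcohol; the acetate masks the C10 oxygen so that after step 9 only one hindered hydroxyl accompanies the hydroperoxide, and being cis to the epoxide it cannot participate in the opening.

Step 9
Reactants: 10 all-cis epoxy acetate
Product: 11 (1S,2S,3S,5R)-3-hydroperoxy-2-hydroxy-3,5-dimethylcyclohexyl acetate (hydroperoxide trans to the ring methyl, to the hydroxyl and to the acetate)
Conditions: anhydrous H2O2 in Et2O (excess), H3PMo12O40 (cat.), Et2O, 0 °C → rt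
Reagents that add atoms: hydrogen peroxide, OO
Why: The acidic polyoxomolybdate activates the epoxide oxygen and H2O2 attacks the tertiary carbon (C6 of the target) from the face opposite the departing oxygen in a borderline SN2 opening, forming the C6–O1 bond. The closest known reaction type is the molybdenum- or acid-catalysed perhydrolysis of epoxides with ethereal H2O2, which gives β-hydroxy hydroperoxides by attack at the more substituted carbon with inversion. No ring is closed; the carbocycle serves only as the template that is cut in step 12. The one new stereocentre, C6, is controlled by the epoxide configuration from step 7 through inversion, so the hydroperoxide ends trans to the ring methyl (C8) and to the oxygens on C5 and C10. Regioselectivity is needed and is secured three ways: the tertiary carbon carries positive charge best, the secondary epoxide carbon is deactivated by the neighbouring acetoxy-bearing carbon, and attack at C6 is the trans-diaxial (Fürst–Plattner) opening of the half-chair with the ring methyl and the acetate equatorial, whereas attack at C5 would need the conformer with three axial groups. Stereospecificity requires that no free cation forms, which the weakly acidic catalyst, the ether solvent and the large excess of nucleophile should favour; anhydrous H2O2 suppresses hydrolysis to the triol.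

Step 10
Reactants: 11 hydroperoxy hydroxy acetate
Product: 12 (1S,2S,3S,5R)-2-hydroxy-3-[(2-methoxypropan-2-yl)peroxy]-3,5-dimethylcyclohexyl acetate
Conditions: 2-methoxypropene (1.2 equiv), pyridinium p-toluenesulfonate (cat.), CH2Cl2, 0 °C; Et3N quench
Reagents that add atoms: 2-methoxypropene, COC(C)=C
Why: Acid-catalysed peroxyketalisation; the hydroperoxide is far more reactive toward the oxocarbenium ion than the hindered axial hydroxyl, and a cyclic 1,2,4-trioxane cannot form because OOH and OH are trans-diaxial.

Step 11
Reactants: 12 peroxyketal acetate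
Product: 13 (1S,2S,3S,5R)-3-[(2-methoxypropan-2-yl)peroxy]-3,5-dimethylcyclohexane-1,2-diol
Conditions: K2CO3, MeOH, 0 °C → rt
Reagents that add atoms: none
Why: Base-catalysed methanolysis of the acetate; a peroxyketal without α-hydrogens is stable to carbonate, and the cis-diol is freed for cleavage.

Step 12
Reactants: 13 peroxyketal diol
Product: 14 (2S,4S)-2-[(2-methoxypropan-2-yl)peroxy]-2,4-dimethylhexanedial
Conditions: NaIO4, THF/H2O (pH 7 phosphate buffer), 0 °C
Reagents that add atoms: none
Why: Malaprade glycol cleavage through the cyclic periodate ester cuts C5–C10 and opens the template into the chain, with the C5 aldehyde on the quaternary peroxide carbon and the C10 aldehyde at the unhindered end; neutral buffer protects the peroxyketal.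

Step 13
Reactants: 15 (6-bromohexyl)benzene
Product: 16 triphenyl(6-phenylhexyl)phosphonium bromide
Conditions: PPh3, MeCN, reflux
Reagents that add atoms: triphenylphosphine, c1ccc(cc1)P(c1ccccc1)c1ccccc1
Why: SN2 quaternisation of the phosphine by the primary bromide.

Step 14
Reactants: 14 dialdehyde; 16 phosphonium bromide
Product: 18 (2S,4R,6Z)-2-[(2-methoxypropan-2-yl)peroxy]-2,4-dimethyl-12-phenyldodec-6-enal, via phosphonium ylide 17 (not isolated)
Conditions: 16, NaN(SiMe3)2, THF, −78 → 0 °C; then added to 14 (1.0 equiv of ylide), THF, −78 °C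
Reagents that add atoms: none
Why: Wittig olefination with a non-stabilised ylide at low temperature; the C10 aldehyde on a methylene should react much faster than the quaternary-flanked C5 aldehyde, and the alkene geometry is irrelevant because the bond is saturated in step 17.

Step 15
Reactants: 19 (R)-4-benzyl-1,3-oxazolidin-2-one; 20 (diethoxyphosphoryl)acetic acid
Product: 22 diethyl {2-[(4R)-4-benzyl-2-oxo-1,3-oxazolidin-3-yl]-2-oxoethyl}phosphonate, via mixed pivalic anhydride 21 (not isolated)
Conditions: 20, t-BuCOCl, Et3N, THF, −20 °C; then 19, LiCl, −20 °C → rt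
Reagents that add atoms: none
Why: N-acylation of the oxazolidinone by a mixed anhydride with LiCl assistance, the standard way to N-acyl oxazolidinones from carboxylic acids.

Step 16
Reactants: 18 peroxy aldehyde; 22 phosphonoacetyl imide
Product: 23 (4R)-4-benzyl-3-[(2E,4S,6R,8Z)-4-[(2-methoxypropan-2-yl)peroxy]-4,6-dimethyl-14-phenyltetradeca-2,8-dienoyl]-1,3-oxazolidin-2-one
Conditions: LiCl, i-Pr2NEt, MeCN, rt
Reagents that add atoms: none
Why: Masamune–Roush variant of the Horner–Wadsworth–Emmons reaction; the mild amine/LiCl conditions suit an α-peroxy aldehyde that has no α-hydrogen, and the stabilised phosphonate gives the E-alkene, forming the C4=C5 bond.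

Step 17
Reactants: 23 dienoyl imide
Product: 24 (4R)-4-benzyl-3-[(4R,6R)-4-[(2-methoxypropan-2-yl)peroxy]-4,6-dimethyl-14-phenyltetradecanoyl]-1,3-oxazolidin-2-one
Conditions: 2-nitrobenzenesulfonohydrazide (excess), Et3N, CH2Cl2, rt
Reagents that add atoms: none
Why: Diimide generated in the flask transfers H2 concertedly to both 1,2-disubstituted C=C bonds (the isolated Z-alkene and the acyl-activated E-alkene) without touching the O–O bond, which catalytic hydrogenation would cleave.

Step 18
Reactants: 24 saturated imide
Product: 26 (4R)-4-benzyl-3-[(2R,4S,6R)-4-[(2-methoxypropan-2-yl)peroxy]-2,4,6-trimethyl-14-phenyltetradecanoyl]-1,3-oxazolidin-2-one, via sodium enolate 25 (not isolated)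
Conditions: NaN(SiMe3)2, THF, −78 °C; MeI, −78 → −40 °C
Reagents that add atoms: iodomethane, CI
Why: Evans alkylation; the chelated Z-enolate is methylated on the face opposite the benzyl group, which with the (R)-auxiliary gives (R) at C4 independently of C6 and C8, and the low temperature and excess MeI are chosen so that alkylation outruns attack of the enolate on the peroxide.

Step 19
Reactants: 26 methylated imide
Product: 27 (2R,4S,6R)-4-[(2-methoxypropan-2-yl)peroxy]-2,4,6-trimethyl-14-phenyltetradecanoic acid
Conditions: LiOH, H2O2, THF/H2O, 0 °C; aq. Na2SO3; cold dilute HCl to pH 4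
Reagents that add atoms: hydrogen peroxide (as LiOOH), OO
Why: Hydroperoxide anion attacks the exocyclic imide carbonyl selectively (standard auxiliary cleavage) without epimerising C4; the peroxyketal is inert to basic peroxide and to sulfite.

Step 20
Reactants: 27 carboxylic acid
Product: 29 tert-butyl (4R,6S,8R)-6-[(2-methoxypropan-2-yl)peroxy]-4,6,8-trimethyl-3-oxo-16-phenylhexadecanoate, via acyl imidazolide 28 (not isolated)
Conditions: 1,1'-carbonyldiimidazole, THF, rt; then Mg(O2CCH2CO2t-Bu)2, THF, rt; aq. NH4Cl
Reagents that add atoms: magnesium bis(3-tert-butoxy-3-oxopropanoate), [Mg+2].CC(C)(C)OC(=O)CC([O-])=O.CC(C)(C)OC(=O)CC([O-])=O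
Why: Masamune–Brooks homologation; the acyl imidazolide C-acylates the magnesium malonate half-ester and decarboxylation gives the β-keto ester (C2–C3 bond) under near-neutral conditions that should not enolise C4.

Step 21
Reactants: 29 β-keto tert-butyl ester
Product: 32 2-[(3S,4R,6S)-3-hydroxy-4,6-dimethyl-6-[(2R)-2-methyl-10-phenyldecyl]-1,2-dioxan-3-yl]acetic acid (target), via hydroperoxy keto ester 30 (not isolated), via hemiketal tert-butyl ester 31 (not isolated)
Conditions: CF3CO2H, CH2Cl2, H2O (trace), 0 °C
Reagents that add atoms: none
Why: Acid removes the peroxyketal and the freed hydroperoxide adds to the C3 ketone (6-exo-trig) to close the 1,2-dioxane; ring–chain equilibration sets C3 with the hydroxyl axial (anomeric) and cis to the equatorial C4 methyl. The same acid then cleaves the tert-butyl ester by E1 loss of isobutene, so the masked β-keto acid never meets base.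

## Compound list

1 | (R)-(+)-pulegone, (5R)-5-methyl-2-(propan-2-ylidene)cyclohexan-1-one | C[C@@H]1CCC(=C(C)C)C(=O)C1 | starting material
2 | pulegone oxide, (6R)-2,2,6-trimethyl-1-oxaspiro[2.5]octan-4-one (both spiro epimers) | C[C@@H]1CCC2(OC2(C)C)C(=O)C1 | intermediate
3 | (5R)-5-methyl-2-(phenylsulfanyl)cyclohexan-1-one (both C2 epimers) | C[C@@H]1CCC(Sc2ccccc2)C(=O)C1 | intermediate
4 | (5R)-5-methyl-2-(phenylsulfinyl)cyclohexan-1-one | C[C@@H]1CCC(S(=O)c2ccccc2)C(=O)C1 | intermediate (not isolated)
5 | (R)-5-methylcyclohex-2-en-1-one | C[C@@H]1CC=CC(=O)C1 | intermediate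
6 | (5R)-1,5-dimethylcyclohex-2-en-1-ol (both C1 epimers) | C[C@@H]1CC=CC(C)(O)C1 | intermediate
7 | (S)-3,5-dimethylcyclohex-2-en-1-one | C[C@@H]1CC(=O)C=C(C)C1 | intermediate
8 | (1S,5S)-3,5-dimethylcyclohex-2-en-1-ol | C[C@@H]1C[C@H](O)C=C(C)C1 | intermediate
9 | (1S,2S,4R,6R)-4,6-dimethyl-7-oxabicyclo[4.1.0]heptan-2-ol | C[C@@H]1C[C@H](O)[C@@H]2O[C@]2(C)C1 | intermediate
10 | (1S,2S,4R,6R)-4,6-dimethyl-7-oxabicyclo[4.1.0]heptan-2-yl acetate | C[C@@H]1C[C@H](OC(C)=O)[C@@H]2O[C@]2(C)C1 | intermediate (precursor of the key step)
11 | (1S,2S,3S,5R)-3-hydroperoxy-2-hydroxy-3,5-dimethylcyclohexyl acetate | C[C@@H]1C[C@H](OC(C)=O)[C@H](O)[C@](OO)(C)C1 | intermediate (product of the key step)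
12 | (1S,2S,3S,5R)-2-hydroxy-3-[(2-methoxypropan-2-yl)peroxy]-3,5-dimethylcyclohexyl acetate | C[C@@H]1C[C@H](OC(C)=O)[C@H](O)[C@](OOC(C)(C)OC)(C)C1 | intermediate
13 | (1S,2S,3S,5R)-3-[(2-methoxypropan-2-yl)peroxy]-3,5-dimethylcyclohexane-1,2-diol | C[C@@H]1C[C@H](O)[C@H](O)[C@](OOC(C)(C)OC)(C)C1 | intermediate
14 | (2S,4S)-2-[(2-methoxypropan-2-yl)peroxy]-2,4-dimethylhexanedial | O=C[C@](OOC(C)(C)OC)(C)C[C@H](C)CC=O | intermediate
15 | (6-bromohexyl)benzene | BrCCCCCCc1ccccc1 | starting material
16 | triphenyl(6-phenylhexyl)phosphonium bromide | [Br-].c1ccc(cc1)CCCCCC[P+](c1ccccc1)(c1ccccc1)c1ccccc1 | intermediate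
17 | triphenyl(6-phenylhexylidene)phosphorane | c1ccc(cc1)CCCCCC=P(c1ccccc1)(c1ccccc1)c1ccccc1 | intermediate (not isolated)
18 | (2S,4R,6Z)-2-[(2-methoxypropan-2-yl)peroxy]-2,4-dimethyl-12-phenyldodec-6-enal | O=C[C@](OOC(C)(C)OC)(C)C[C@H](C)C/C=C\CCCCCc1ccccc1 | intermediate
19 | (R)-4-benzyl-1,3-oxazolidin-2-one | O=C1N[C@H](Cc2ccccc2)CO1 | starting material
20 | (diethoxyphosphoryl)acetic acid | CCOP(=O)(OCC)CC(=O)O | starting material
21 | (diethoxyphosphoryl)acetic pivalic anhydride | CCOP(=O)(OCC)CC(=O)OC(=O)C(C)(C)C | intermediate (not isolated)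
22 | diethyl {2-[(4R)-4-benzyl-2-oxo-1,3-oxazolidin-3-yl]-2-oxoethyl}phosphonate | CCOP(=O)(OCC)CC(=O)N1[C@H](Cc2ccccc2)COC1=O | intermediate
23 | (4R)-4-benzyl-3-[(2E,4S,6R,8Z)-4-[(2-methoxypropan-2-yl)peroxy]-4,6-dimethyl-14-phenyltetradeca-2,8-dienoyl]-1,3-oxazolidin-2-one | O=C(/C=C/[C@](OOC(C)(C)OC)(C)C[C@H](C)C/C=C\CCCCCc1ccccc1)N1[C@H](Cc2ccccc2)COC1=O | intermediate
24 | (4R)-4-benzyl-3-[(4R,6R)-4-[(2-methoxypropan-2-yl)peroxy]-4,6-dimethyl-14-phenyltetradecanoyl]-1,3-oxazolidin-2-one | O=C(CC[C@](OOC(C)(C)OC)(C)C[C@H](C)CCCCCCCCc1ccccc1)N1[C@H](Cc2ccccc2)COC1=O | intermediate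
25 | sodium (Z)-enolate of 24 | [Na+].[O-]/C(=C\C[C@](OOC(C)(C)OC)(C)C[C@H](C)CCCCCCCCc1ccccc1)N1[C@H](Cc2ccccc2)COC1=O | intermediate (not isolated)
26 | (4R)-4-benzyl-3-[(2R,4S,6R)-4-[(2-methoxypropan-2-yl)peroxy]-2,4,6-trimethyl-14-phenyltetradecanoyl]-1,3-oxazolidin-2-one | O=C([C@H](C)C[C@](OOC(C)(C)OC)(C)C[C@H](C)CCCCCCCCc1ccccc1)N1[C@H](Cc2ccccc2)COC1=O | intermediate
27 | (2R,4S,6R)-4-[(2-methoxypropan-2-yl)peroxy]-2,4,6-trimethyl-14-phenyltetradecanoic acid | OC(=O)[C@H](C)C[C@](OOC(C)(C)OC)(C)C[C@H](C)CCCCCCCCc1ccccc1 | intermediate
28 | (2R,4S,6R)-1-(1H-imidazol-1-yl)-4-[(2-methoxypropan-2-yl)peroxy]-2,4,6-trimethyl-14-phenyltetradecan-1-one | O=C([C@H](C)C[C@](OOC(C)(C)OC)(C)C[C@H](C)CCCCCCCCc1ccccc1)n1ccnc1 | intermediate (not isolated)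
29 | tert-butyl (4R,6S,8R)-6-[(2-methoxypropan-2-yl)peroxy]-4,6,8-trimethyl-3-oxo-16-phenylhexadecanoate | CC(C)(C)OC(=O)CC(=O)[C@H](C)C[C@](OOC(C)(C)OC)(C)C[C@H](C)CCCCCCCCc1ccccc1 | intermediate
30 | tert-butyl (4R,6S,8R)-6-hydroperoxy-4,6,8-trimethyl-3-oxo-16-phenylhexadecanoate | CC(C)(C)OC(=O)CC(=O)[C@H](C)C[C@](OO)(C)C[C@H](C)CCCCCCCCc1ccccc1 | intermediate (not isolated)
31 | tert-butyl 2-[(3S,4R,6S)-3-hydroxy-4,6-dimethyl-6-[(2R)-2-methyl-10-phenyldecyl]-1,2-dioxan-3-yl]acetate | C[C@H](CCCCCCCCc1ccccc1)C[C@@]1(C)C[C@@H](C)[C@](O)(CC(=O)OC(C)(C)C)OO1 | intermediate (not isolated)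
32 | 2-[(3S,4R,6S)-3-hydroxy-4,6-dimethyl-6-[(2R)-2-methyl-10-phenyldecyl]-1,2-dioxan-3-yl]acetic acid | C[C@H](CCCCCCCCc1ccccc1)C[C@@]1(C)C[C@@H](C)[C@](O)(CC(=O)O)OO1 | target

## Step count and least certain steps

Total step count: 21 (19 on the main line plus the preparations of 16 and 22). Longest linear sequence: 19 steps (steps 1–12, 14, 16–21).

**Step 9 (key step).**
- Risk: ionisation of the activated tertiary epoxide ahead of nucleophilic capture. That would erode the inversion at C6, allow a hydride-shift (Meinwald-type) rearrangement, or let adventitious water compete. The electron-withdrawing acetate slows the opening and so lengthens exposure to the acid.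
- Fallback, from 9, returning at 13: the acetate is omitted. Free epoxy alcohol 9 is perhydrolysed as a 2,3-epoxy alcohol, whose hydroxyl can bind the molybdenum centre next to the epoxide oxygen and activate the ring without the inductive brake of the ester. This should give (1S,2S,3S,5R)-3-hydroperoxy-3,5-dimethylcyclohexane-1,2-diol F1. The hydroperoxide of F1, the most reactive oxygen toward the oxocarbenium ion, is then ketalised with one equivalent of 2-methoxypropene (pyridinium p-toluenesulfonate, CH2Cl2, −40 °C) to give 13 directly, and steps 8 and 11 fall away. The price is the chemoselectivity between the hydroperoxide and the cis-diol, which the main route avoids.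

**Step 14.**
- Risk: insufficient site selectivity of the ylide between the two aldehydes, and base-induced enolisation of the C10 aldehyde followed by intramolecular aldol closure onto C5.
- Fallback, from 14, returning at 23: the ends are differentiated by reduction before any carbanion is used. NaBH(OAc)3 (CH2Cl2, 0 °C) should reduce only the unhindered aldehyde, giving (2S,4R)-6-hydroxy-2-[(2-methoxypropan-2-yl)peroxy]-2,4-dimethylhexanal F2. Masamune–Roush olefination of F2 with 22 gives (4R)-4-benzyl-3-[(2E,4S,6R)-8-hydroxy-4-[(2-methoxypropan-2-yl)peroxy]-4,6-dimethyloct-2-enoyl]-1,3-oxazolidin-2-one F3. Dess–Martin oxidation then gives (4R)-4-benzyl-3-[(2E,4S,6S)-4-[(2-methoxypropan-2-yl)peroxy]-4,6-dimethyl-8-oxooct-2-enoyl]-1,3-oxazolidin-2-one F4, now the only aldehyde, which takes up ylide 17 at −78 °C to give 23.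

**Step 18.**
- Risk: intramolecular attack of the C4 enolate on the proximal peroxide oxygen (four-membered ether formation with loss of the ketal alkoxide) competing with methylation, or incomplete alkylation of the hindered enolate.
- Fallback, from 18, returning at 29: the methyl is brought in with the olefination reagent and C4 is set by separation, not by an enolate. The dianion (NaH, then n-BuLi, THF) of tert-butyl 4-(diethoxyphosphoryl)-3-oxopentanoate F5 is condensed with 18. F5 is made from commercial 2-(diethoxyphosphoryl)propanoic acid by the homologation of step 20. The product is tert-butyl (4E,6S,8R,10Z)-6-[(2-methoxypropan-2-yl)peroxy]-4,6,8-trimethyl-3-oxo-16-phenylhexadeca-4,10-dienoate F6. Diimide in large excess gives 29 together with its C4 epimer, tert-butyl (4S,6S,8R)-6-[(2-methoxypropan-2-yl)peroxy]-4,6,8-trimethyl-3-oxo-16-phenylhexadecanoate F7. After step 21 the target 32 is separated by chromatography from 2-[(3R,4S,6S)-3-hydroxy-4,6-dimethyl-6-[(2R)-2-methyl-10-phenyldecyl]-1,2-dioxan-3-yl]acetic acid F8, which is re-equilibrated through its open keto form (catalytic acid) and recycled.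

**Step 21.**
- Risk: acid-promoted enolisation of the ring-opened ketone toward C4 (epimerisation), decarboxylation of the open β-keto acid, or acid-induced rearrangement of the tertiary peroxide during the slower ester cleavage.
- Fallback, from 27, returning at 32: the ester is changed to one removed by fluoride, and the two deprotections are separated. Step 20 is run with the magnesium salt of mono-[2-(trimethylsilyl)ethyl] malonate to give 2-(trimethylsilyl)ethyl (4R,6S,8R)-6-[(2-methoxypropan-2-yl)peroxy]-4,6,8-trimethyl-3-oxo-16-phenylhexadecanoate F9. Pyridinium p-toluenesulfonate in aqueous THF removes the peroxyketal and closes the ring to 2-(trimethylsilyl)ethyl 2-[(3S,4R,6S)-3-hydroxy-4,6-dimethyl-6-[(2R)-2-methyl-10-phenyldecyl]-1,2-dioxan-3-yl]acetate F10. Tris(dimethylamino)sulfonium difluorotrimethylsilicate (DMF, 0 °C, buffered with acetic acid) then frees the acid 32 without strong acid or hydroxide.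

## Further compounds

F1 | step 9 | (1S,2S,3S,5R)-3-hydroperoxy-3,5-dimethylcyclohexane-1,2-diol | C[C@@H]1C[C@H](O)[C@H](O)[C@](OO)(C)C1
F2 | step 14 | (2S,4R)-6-hydroxy-2-[(2-methoxypropan-2-yl)peroxy]-2,4-dimethylhexanal | O=C[C@](OOC(C)(C)OC)(C)C[C@H](C)CCO
F3 | step 14 | (4R)-4-benzyl-3-[(2E,4S,6R)-8-hydroxy-4-[(2-methoxypropan-2-yl)peroxy]-4,6-dimethyloct-2-enoyl]-1,3-oxazolidin-2-one | O=C(/C=C/[C@](OOC(C)(C)OC)(C)C[C@H](C)CCO)N1[C@H](Cc2ccccc2)COC1=O
F4 | step 14 | (4R)-4-benzyl-3-[(2E,4S,6S)-4-[(2-methoxypropan-2-yl)peroxy]-4,6-dimethyl-8-oxooct-2-enoyl]-1,3-oxazolidin-2-one | O=C(/C=C/[C@](OOC(C)(C)OC)(C)C[C@H](C)CC=O)N1[C@H](Cc2ccccc2)COC1=O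
F5 | step 18 | tert-butyl 4-(diethoxyphosphoryl)-3-oxopentanoate (racemic) | CCOP(=O)(OCC)C(C)C(=O)CC(=O)OC(C)(C)C
F6 | step 18 | tert-butyl (4E,6S,8R,10Z)-6-[(2-methoxypropan-2-yl)peroxy]-4,6,8-trimethyl-3-oxo-16-phenylhexadeca-4,10-dienoate | CC(C)(C)OC(=O)CC(=O)/C(C)=C/[C@](OOC(C)(C)OC)(C)C[C@H](C)C/C=C\CCCCCc1ccccc1
F7 | step 18 | tert-butyl (4S,6S,8R)-6-[(2-methoxypropan-2-yl)peroxy]-4,6,8-trimethyl-3-oxo-16-phenylhexadecanoate | CC(C)(C)OC(=O)CC(=O)[C@@H](C)C[C@](OOC(C)(C)OC)(C)C[C@H](C)CCCCCCCCc1ccccc1
F8 | step 18 | 2-[(3R,4S,6S)-3-hydroxy-4,6-dimethyl-6-[(2R)-2-methyl-10-phenyldecyl]-1,2-dioxan-3-yl]acetic acid | C[C@H](CCCCCCCCc1ccccc1)C[C@@]1(C)C[C@H](C)[C@@](O)(CC(=O)O)OO1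
F9 | step 21 | 2-(trimethylsilyl)ethyl (4R,6S,8R)-6-[(2-methoxypropan-2-yl)peroxy]-4,6,8-trimethyl-3-oxo-16-phenylhexadecanoate | C[Si](C)(C)CCOC(=O)CC(=O)[C@H](C)C[C@](OOC(C)(C)OC)(C)C[C@H](C)CCCCCCCCc1ccccc1
F10 | step 21 | 2-(trimethylsilyl)ethyl 2-[(3S,4R,6S)-3-hydroxy-4,6-dimethyl-6-[(2R)-2-methyl-10-phenyldecyl]-1,2-dioxan-3-yl]acetate | C[C@H](CCCCCCCCc1ccccc1)C[C@@]1(C)C[C@@H](C)[C@](O)(CC(=O)OCC[Si](C)(C)C)OO1
A1 | alternative 1 | cis-3,6-dimethylcyclohept-4-en-1-one (meso) | C[C@@H]1CC(=O)C[C@H](C)C=C1
A2 | alternative 1 | 1,1,3,3-tetrabromopropan-2-one | BrC(Br)C(=O)C(Br)Br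
A3 | alternative 1 | (2E,4E)-hexa-2,4-diene | C/C=C/C=C/C
A4 | alternative 2 | methyl (E)-6-[(2-methoxypropan-2-yl)peroxy]-4,6,8-trimethyl-3-oxo-16-phenylhexadec-4-enoate | C[C@H](CCCCCCCCc1ccccc1)C[C@@](OOC(C)(C)OC)(C)/C=C(\C)C(=O)CC(=O)OC
A5 | alternative 2 | (2S,4R)-2-[(2-methoxypropan-2-yl)peroxy]-2,4-dimethyl-12-phenyldodecanal | O=C[C@](OOC(C)(C)OC)(C)C[C@H](C)CCCCCCCCc1ccccc1
A6 | alternative 2 | methyl 4-(diethoxyphosphoryl)-3-oxopentanoate | CCOP(=O)(OCC)C(C)C(=O)CC(=O)OC
A7 | alternative 3 | methyl 2-[3-methoxy-4,6-dimethyl-6-((E)-2-methyl-4-oxobut-2-enyl)-1,2-dioxan-3-yl]acetate | O=C/C=C(\C)C[C@@]1(C)C[C@H](C)[C@@](OC)(CC(=O)OC)OO1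
A8 | alternative 3 | methyl 2-(3,6-dimethoxy-4,6-dimethyl-1,2-dioxan-3-yl)acetate (C3 and C4 as in A7, both C6 epimers) | COC1(C)C[C@H](C)[C@@](OC)(CC(=O)OC)OO1
A9 | alternative 3 | trimethyl{[(1E)-3-methylbuta-1,3-dien-1-yl]oxy}silane | C=C(C)/C=C/O[Si](C)(C)C
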